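## Structural features

- The target is a depside: two benzene rings joined by one aryl ester and no other ring. Ring A (locants C1–C6) is a methyl benzoate with a hydroxyl at C2, the depside oxygen at C4 and a 2-oxononyl chain (CH2–CO–C7H15) at C6. Ring B (C1'–C6') is a benzoyl unit with hydroxyls at C2' and C4' and the same chain at C6'.
- There is no stereocentre, so the whole problem is one of regiochemistry and functional-group tolerance.
- The aryl ester is an activated ester, because its leaving group is a phenol, and it is the most fragile bond.
- Each Ar–CH2–C(=O) unit has acidic benzylic hydrogens and sits ortho to an ester carbonyl. Under acid or base its enol oxygen can close onto that carbonyl to give a 3-heptylisocoumarin; on ring B this would expel ring A and destroy the depside.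
- The hydroxyls at C2 and C2' are hydrogen-bonded to their neighbouring carbonyl groups and are far less nucleophilic than the oxygens at C4 and C4'. The route uses this difference for regiocontrol.
- The real difficulty is to install two enolisable keto arms next to two esters, and then to unmask three phenols, without strong acid or base.
- The key step exploits the fact that C6 and C6' carry identical arms and each lies ortho to an ester carbonyl. A C6,C6'-dibromide can therefore take up one enolate equivalent of 2-nonanone twice, the ester carbonyls activating the adjacent C–Br bonds.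

## Logic of the disconnections

**18 ⇒ 17.** The three phenolic O–CH2Ph bonds are cut. Benzyl ethers are chosen in place of methoxymethyl ethers for three reasons:
- they come off by neutral hydrogenolysis, whereas acetal ethers would need mineral acid in an alcohol, which invites alcoholysis of the aryl ester and isocoumarin closure of either arm;
- they tolerate acid chloride formation, which ortho-acetal ethers do not;
- they avoid the carcinogenic chloromethyl ether reagent.

The forward step requires that no aryl halide remains and that the ketones and both esters are inert to H2 over palladium.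

**17 ⇒ 10 + two 13.** The C6–CH2 and C6'–CH2 bonds are cut. This removes both side chains at once and leaves a dibromide whose ortho substituents are small, so the hindered depside ester can be made before the arms exist. The forward step must arylate C1 of the nonanone unit only, once per bromide, in a medium that neither enolises the products nor attacks the aryl ester. The skeleton of 10 is the required dibromo depside; only the ether groups differ from the acetal-protected version.

**13 ⇒ 11.** The O–Si bond is cut. The demand is kinetic deprotonation at the methyl group, so that the double bond of 13 is terminal.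

**10 ⇒ 9 ⇒ 8.** The ester O–CH3 bond is cut, and the carboxyl at C1 of ring A is taken back to a formyl group. Keeping C1 as an aldehyde during assembly supplies the hydrogen bond that differentiates the two ring A hydroxyls, and lets both rings come from one intermediate. The demands are an aldehyde oxidation and a carboxylate methylation that leave the depside ester alone.

**8 ⇒ 7.** The C2 O–benzyl bond of ring A is cut. Protecting this hydroxyl after the depside bond is made avoids any temporary group on the C4 oxygen. Selective protection of a 2,4-dihydroxy precursor would put the group on C4, the more reactive oxygen, and not on C2. The forward alkylation must be mild enough to spare the aryl ester.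

**7 ⇒ 5 + 3.** The depside C1'(=O)–O–C4 bond is cut, giving a protected ring B acid and an unprotected ring A dihydroxy aldehyde. The forward step must acylate only the C4 hydroxyl of 3; the C6 hydroxyl of 3 (C2 of ring A) is held in a hydrogen bond to the formyl group.

**5 ⇒ 4 ⇒ 3.** The carboxyl is taken back to the aldehyde and the two O–benzyl bonds are cut. Ring B thus derives from the same aldehyde as ring A. The forward steps are exhaustive benzylation and a chlorite oxidation.

**3 ⇒ 1.** The ring C–CHO bond is cut, leading to a symmetrical commercial bromoresorcinol. Formylation must occur at C4 (equivalent to C6) and not at C2 between the hydroxyls.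

## Other disconnections considered

**Alternative 1:** biomimetic aldol aromatisation.
- Cut: the C1'–C6' bond of ring B. The benzoyl ring is opened to a poly-β-carbonyl chain already esterified to the C4 oxygen of ring A.
- Forward key step: the aryl 8-(2-heptyl-1,3-dioxolan-2-yl)-3,5,7-trioxooctanoate A2 would be made by trapping a thermally generated acylketene with the ring A phenol. Mild base then acid should make C2 add to the C7 ketone; dehydration and enolisation give the bis-dioxolane depside A1.
- In its favour: ring B is born with both hydroxyls free and with the depside ester already in place. No halogen, tin or palladium is used. The aldol/dehydration sequence follows the biosynthetic logic of orsellinate-type rings.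
- Against it here:
  - The enolates of A2 have other exits. An enol oxygen can attack the activated aryl ester and form a pyranone with loss of ring A, and Claisen-type C-acylation is also possible.
  - Only the ring B arm is solved. Ring A must arrive with its own ketal-protected arm, made by a separate method.
  - The two dioxolanes need aqueous acid at the end, the conditions under which an oxononyl arm closes onto its ortho ester.
- Comparison:
  - Structure: the alternative builds ring B from acyclic carbons and is better in needing no phenol protection on ring B. The chosen plan uses two intact aromatic rings and the twofold symmetry of the arms, which the alternative does not.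
  - Mechanism: both key steps are base-free or nearly so. The alternative depends on one cyclisation mode winning over several; the chosen plan depends on a well-behaved catalytic cycle.
  - Step economy: the alternative is longer, since the triketo chain and the ring A arm each need several steps.

**Alternative 2:** twofold carbonylative coupling.
- Cut: both bonds flanking each ketone carbonyl (CH2–CO and CO–C7H15 in both arms). This leads to the bis(bromomethyl) depside triacetate A4, carbon monoxide A6 and heptylzinc bromide A5.
- Forward key step: Pd(PPh3)4 adds to each benzylic C–Br bond, A6 inserts, A5 transmetalates, and reductive elimination gives the triacetate A3.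
- In its favour: four C–C bonds form in one operation. The carbon skeleton of A4 is a simple 6,6'-dimethyl depside of the lecanorate type. The alkyl chain is introduced last and could be varied. No strong base is present.
- Against it here:
  - Radical bromination of two aryl methyl groups on an oxygenated depside competes with ring bromination and over-bromination.
  - An ortho-(bromomethyl) benzoate lactonises readily to a phthalide; on ring B this would expel ring A.
  - Direct benzyl–alkyl coupling without insertion of A6, and β-hydride loss from the heptyl–palladium species, compete at both sites.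
  - Three aryl acetates must finally be cleaved by a nucleophile in the presence of the depside aryl ester and the enolisable ketones.
- Comparison:
  - Structure: the alternative is the equal of the chosen plan in using the symmetry of the two arms.
  - Step economy: it is probably the equal or the better, provided A4 is reached in few steps.
  - Mechanism: the chosen plan needs two bond-forming events, not four, uses no toxic gas, and ends with a neutral deprotection in place of a chemoselective ester cleavage.

**Alternative 3:** Diels–Alder benzannulation.
- Cut: ring B across C1'–C2' and C5'–C6'. This leads to the aryl alkynoate A8 (the ring A phenol esterified with a 4-substituted but-2-ynoic acid carrying the ketal-protected chain) and 1-methoxy-1,3-bis(trimethylsilyloxy)buta-1,3-diene A9.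
- Forward key step: cycloaddition of A9 to the triple bond of A8, then loss of the methoxy group and of the silyl groups, aromatises ring B and gives A7.
- In its favour: the polarity of diene and ynoate places the C2' and C4' hydroxyls and the C6' arm unambiguously. These hydroxyls need no protection, and no transition metal is used.
- Against it here:
  - An ynoate with a CH2 substituent at the β-carbon is a sluggish dienophile and needs heat.
  - Under heat the nucleophilic silyl ketene acetal A9 may attack the aryl ester, and the propargylic system may isomerise to an allenoate.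
  - Ring A must be prepared beforehand with its arm and with two kinds of acid-labile protection, so the arm problem of ring A is only postponed.
  - Aqueous acid is needed at the end.
- Comparison:
  - Structure: the alternative is the better on regiocontrol of ring B oxygenation, which it sets with no selective formylation or acylation. It is the weaker in not using the symmetry of the arms.
  - Mechanism: a thermal pericyclic or stepwise addition against a competing acyl transfer, versus a catalytic coupling under neutral fluoride conditions.
  - Step economy: the alternative has the longer linear sequence because ring A with its arm is a multistep intermediate.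

Key step: step 9

## Route

Remark on the chemistry: the skeletons of the dibromo depside and of the coupled diketone are kept as required; the three phenol protecting groups are benzyl, not methoxymethyl, for the reasons set out above.

Step 1
Reactants: 1 5-bromobenzene-1,3-diol
Product: 3 2-bromo-4,6-dihydroxybenzaldehyde, via aryl iminium chloride 2 (not isolated)
Conditions: POCl3, DMF, MeCN, 0 °C → rt; then H2O, 50 °C
Reagents that add atoms: N,N-dimethylformamide CN(C)C=O; water O
Why: Vilsmeier–Haack formylation. The chloroiminium ion should attack C4 (equivalent to C6) of the resorcinol, which is para to one hydroxyl and ortho to the other and less crowded than C2 between the two hydroxyls. Water then hydrolyses iminium salt 2 and any O-formyl groups.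

Step 2
Reactants: 3 2-bromo-4,6-dihydroxybenzaldehyde
Product: 4 2,4-bis(benzyloxy)-6-bromobenzaldehyde
Conditions: BnBr (2.3 equiv), K2CO3, DMF, 60 °C
Reagents that add atoms: benzyl bromide BrCc1ccccc1
Why: Williamson ether synthesis. Warming is used so that the hydrogen-bonded hydroxyl next to the formyl group is alkylated as well; the aldehyde and the aryl bromide are inert.

Step 3
Reactants: 4 2,4-bis(benzyloxy)-6-bromobenzaldehyde
Product: 5 2,4-bis(benzyloxy)-6-bromobenzoic acid
Conditions: NaClO2, NaH2PO4, 2-methylbut-2-ene, t-BuOH/THF/H2O, rt
Reagents that add atoms: sodium chlorite [Na+].[O-]Cl=O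
Why: Pinnick (Lindgren–Kraus) oxidation. The alkene scavenger removes hypochlorous acid so that the electron-rich ring is not chlorinated; benzyl ethers and the bromide are stable in the buffered, weakly acidic medium.

Step 4
Reactants: 5 2,4-bis(benzyloxy)-6-bromobenzoic acid; 3 2-bromo-4,6-dihydroxybenzaldehyde
Product: 7 3-bromo-4-formyl-5-hydroxyphenyl 2,4-bis(benzyloxy)-6-bromobenzoate, via acid chloride 6 (not isolated)
Conditions: (COCl)2, cat. DMF, CH2Cl2, 0 °C → rt, concentrate; then 3 (1.05 equiv), Et3N, cat. DMAP, CH2Cl2, −20 °C → rt
Reagents that add atoms: none
Why: DMAP-catalysed acylation of a phenol by an acid chloride; benzyl ethers tolerate oxalyl chloride, which ortho-acetal ethers would not. In 3 the hydroxyl para to the formyl group is unhindered and the more acidic, while the other is held in a hydrogen bond to the aldehyde, so one equivalent of 6 at low temperature should acylate the para oxygen only.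

Step 5
Reactants: 7 3-bromo-4-formyl-5-hydroxyphenyl 2,4-bis(benzyloxy)-6-bromobenzoate
Product: 8 3-(benzyloxy)-5-bromo-4-formylphenyl 2,4-bis(benzyloxy)-6-bromobenzoate
Conditions: BnBr (1.3 equiv), K2CO3, dry DMF, rt
Reagents that add atoms: benzyl bromide BrCc1ccccc1
Why: Williamson ether synthesis on the only remaining hydroxyl. Room temperature and dry solvent are chosen so that the di-ortho-substituted, hence shielded, aryl ester is not cleaved.

Step 6
Reactants: 8 3-(benzyloxy)-5-bromo-4-formylphenyl 2,4-bis(benzyloxy)-6-bromobenzoate
Product: 9 2-(benzyloxy)-4-{[2,4-bis(benzyloxy)-6-bromobenzoyl]oxy}-6-bromobenzoic acid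
Conditions: NaClO2, NaH2PO4, 2-methylbut-2-ene, t-BuOH/THF/H2O, rt
Reagents that add atoms: sodium chlorite [Na+].[O-]Cl=O
Why: Pinnick oxidation, the same transformation as in step 3. The buffered medium near pH 4 leaves the aryl ester and the benzyl ethers untouched.

Step 7
Reactants: 9 2-(benzyloxy)-4-{[2,4-bis(benzyloxy)-6-bromobenzoyl]oxy}-6-bromobenzoic acid
Product: 10 methyl 2-(benzyloxy)-4-{[2,4-bis(benzyloxy)-6-bromobenzoyl]oxy}-6-bromobenzoate
Conditions: MeI, KHCO3, DMF, rt
Reagents that add atoms: iodomethane CI
Why: SN2 O-alkylation of the carboxylate, which is insensitive to the crowding around the carboxyl carbon. Hydrogencarbonate is too weak a base to open the depside ester.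

Step 8
Reactants: 11 nonan-2-one
Product: 13 trimethyl(non-1-en-2-yloxy)silane, via lithium enolate 12 (not isolated)
Conditions: LiN(i-Pr)2 (1.05 equiv), THF, −78 °C, ketone added to base; then Me3SiCl, −78 °C → rt; non-aqueous work-up, distillation
Reagents that add atoms: chlorotrimethylsilane C[Si](C)(C)Cl
Why: Kinetic deprotonation of the methyl group by the hindered amide at low temperature, followed by O-silylation, should give the terminal enol silane. Adding the ketone to excess base prevents equilibration to the internal enolate.

Step 9
Reactants: 10 methyl 2-(benzyloxy)-4-{[2,4-bis(benzyloxy)-6-bromobenzoyl]oxy}-6-bromobenzoate; 13 trimethyl(non-1-en-2-yloxy)silane (two equivalents consumed, 2.6 equiv used)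
Product: 17 methyl 2-(benzyloxy)-4-{[2,4-bis(benzyloxy)-6-(2-oxononyl)benzoyl]oxy}-6-(2-oxononyl)benzoate, via tributyltin enolate 14 (not isolated), via ring B monoketone 15 (not isolated), via ring A monoketone 16 (not isolated)
Conditions: Pd(dba)2 (5 mol %), P(t-Bu)3 (6 mol %), Bu3SnF (2.6 equiv), toluene, 85 °C; aqueous KF wash
Reagents that add atoms: none
Why: Fluoride from Bu3SnF moves the enolate of 13 from silicon to tin, giving Me3SiF and tin enolate 14. Zerovalent palladium bearing one P(t-Bu)3 inserts into a C–Br bond of 10; both bromides lie ortho to an ester carbonyl, which eases the insertion, and they can react in either order, so monoketones 15 and 16 are both passed through. Transmetalation gives a carbon-bound arylpalladium enolate of divalent palladium, and reductive elimination, accelerated by the bulky phosphine, forms the aryl–CH2 bond and returns zerovalent palladium. The closest known reaction type is the palladium-catalysed α-arylation of ketone trimethylsilyl enol ethers with aryl bromides under tin fluoride activation (Kuwajima–Urabe and Kosugi–Migita type). No ring is closed and no stereocentre is formed. The step needs arylation at C1 and not C3 of the nonanone unit, which the terminal double bond of 13 secures because the tin enolate should couple faster than it equilibrates. It needs a single arylation per enolate, which follows from the absence of any base able to re-enolise the more acidic benzylic ketone. It also needs inertness of the aryl ester, the methyl ester and the benzyl ethers, none of which is attacked by a tin enolate or by the catalyst; the same absence of alkoxide or amide base should keep the new keto arms from closing onto their ortho esters.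

Step 10
Reactants: 17 methyl 2-(benzyloxy)-4-{[2,4-bis(benzyloxy)-6-(2-oxononyl)benzoyl]oxy}-6-(2-oxononyl)benzoate
Product: 18 methyl 4-{[2,4-dihydroxy-6-(2-oxononyl)benzoyl]oxy}-2-hydroxy-6-(2-oxononyl)benzoate
Conditions: H2 (1 atm), Pd/C (10 wt % Pd), EtOAc, rt
Reagents that add atoms: none
Why: Catalytic hydrogenolysis of the three aryl benzyl ethers under neutral conditions. The aliphatic ketones and both esters should be untouched, no halogen remains, and neither acid nor base is present to trigger isocoumarin closure or ester exchange.

## Compound list

1 | 5-bromobenzene-1,3-diol | Oc1cc(O)cc(Br)c1 | starting material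
2 | (2-bromo-4,6-dihydroxybenzylidene)dimethyliminium chloride | C[N+](C)=Cc1c(O)cc(O)cc1Br.[Cl-] | intermediate (not isolated)
3 | 2-bromo-4,6-dihydroxybenzaldehyde | O=Cc1c(O)cc(O)cc1Br | intermediate
4 | 2,4-bis(benzyloxy)-6-bromobenzaldehyde | O=Cc1c(OCc2ccccc2)cc(OCc2ccccc2)cc1Br | intermediate
5 | 2,4-bis(benzyloxy)-6-bromobenzoic acid | OC(=O)c1c(OCc2ccccc2)cc(OCc2ccccc2)cc1Br | intermediate
6 | 2,4-bis(benzyloxy)-6-bromobenzoyl chloride | ClC(=O)c1c(OCc2ccccc2)cc(OCc2ccccc2)cc1Br | intermediate (not isolated)
7 | 3-bromo-4-formyl-5-hydroxyphenyl 2,4-bis(benzyloxy)-6-bromobenzoate | O=Cc1c(O)cc(OC(=O)c2c(OCc3ccccc3)cc(OCc3ccccc3)cc2Br)cc1Br | intermediate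
8 | 3-(benzyloxy)-5-bromo-4-formylphenyl 2,4-bis(benzyloxy)-6-bromobenzoate | O=Cc1c(OCc2ccccc2)cc(OC(=O)c2c(OCc3ccccc3)cc(OCc3ccccc3)cc2Br)cc1Br | intermediate
9 | 2-(benzyloxy)-4-{[2,4-bis(benzyloxy)-6-bromobenzoyl]oxy}-6-bromobenzoic acid | OC(=O)c1c(OCc2ccccc2)cc(OC(=O)c2c(OCc3ccccc3)cc(OCc3ccccc3)cc2Br)cc1Br | intermediate
10 | methyl 2-(benzyloxy)-4-{[2,4-bis(benzyloxy)-6-bromobenzoyl]oxy}-6-bromobenzoate | COC(=O)c1c(OCc2ccccc2)cc(OC(=O)c2c(OCc3ccccc3)cc(OCc3ccccc3)cc2Br)cc1Br | intermediate (key-step precursor)
11 | nonan-2-one | CCCCCCCC(C)=O | starting material
12 | lithium non-1-en-2-olate | [Li+].[O-]C(=C)CCCCCCC | intermediate (not isolated)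
13 | trimethyl(non-1-en-2-yloxy)silane | CCCCCCCC(=C)O[Si](C)(C)C | intermediate (key-step precursor)
14 | tributyl(non-1-en-2-yloxy)stannane | CCCCCCCC(=C)O[Sn](CCCC)(CCCC)CCCC | intermediate (not isolated)
15 | methyl 2-(benzyloxy)-4-{[2,4-bis(benzyloxy)-6-(2-oxononyl)benzoyl]oxy}-6-bromobenzoate | CCCCCCCC(=O)Cc1cc(OCc2ccccc2)cc(OCc2ccccc2)c1C(=O)Oc1cc(OCc2ccccc2)c(C(=O)OC)c(Br)c1 | intermediate (not isolated)
16 | methyl 2-(benzyloxy)-4-{[2,4-bis(benzyloxy)-6-bromobenzoyl]oxy}-6-(2-oxononyl)benzoate | CCCCCCCC(=O)Cc1cc(OC(=O)c2c(OCc3ccccc3)cc(OCc3ccccc3)cc2Br)cc(OCc2ccccc2)c1C(=O)OC | intermediate (not isolated)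
17 | methyl 2-(benzyloxy)-4-{[2,4-bis(benzyloxy)-6-(2-oxononyl)benzoyl]oxy}-6-(2-oxononyl)benzoate | CCCCCCCC(=O)Cc1cc(OCc2ccccc2)cc(OCc2ccccc2)c1C(=O)Oc1cc(OCc2ccccc2)c(C(=O)OC)c(CC(=O)CCCCCCC)c1 | intermediate (key-step product)
18 | methyl 4-{[2,4-dihydroxy-6-(2-oxononyl)benzoyl]oxy}-2-hydroxy-6-(2-oxononyl)benzoate | CCCCCCCC(=O)Cc1cc(OC(=O)c2c(O)cc(O)cc2CC(=O)CCCCCCC)cc(O)c1C(=O)OC | target

## Step count and least certain steps

Total step count: 10 steps. Longest linear sequence: 9 steps (steps 1, 2, 3, 4, 5, 6, 7, 9, 10 from compound 1). Step 8 is a one-step side branch.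

**Step 9 (key step).**
- What may go wrong: tin enolate 14 may enolise the newly formed benzylic ketone, whose enolate oxygen can then acylate onto the ortho ester. This is isocoumarin closure, and on ring B it would cleave the depside. Protodebromination, or stalling after the first coupling, are the other likely failures.
- Fallback: starting from 10, the enolate is replaced by a neutral allyl transfer followed by oxidative cleavage.
  - Copper-catalysed substitution of 3-chloro-2-(chloromethyl)prop-1-ene with hexylmagnesium bromide should give 2-(chloromethyl)non-1-ene F1.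
  - A Barbier reaction of F1 with Mg and Bu3SnCl should give tributyl(2-methylidenenonyl)stannane F2.
  - Kosugi–Migita–Stille coupling of 10 with F2 (Pd(PPh3)4, toluene, 100 °C) should give methyl 2-(benzyloxy)-4-{[2,4-bis(benzyloxy)-6-(2-methylidenenonyl)benzoyl]oxy}-6-(2-methylidenenonyl)benzoate F3.
  - Lemieux–Johnson cleavage of the two 1,1-disubstituted alkenes of F3 (cat. OsO4, NaIO4, 2,6-lutidine, dioxane/H2O) returns the route to 17.

**Step 4.**
- What may go wrong: the hindered acid chloride may react slowly, allowing acylation of both hydroxyls of 3 or loss of regiocontrol.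
- Fallback: starting from 3, the C4 oxygen is made the only free hydroxyl before the depside bond is formed.
  - Selective silylation (i-Pr3SiCl, imidazole, CH2Cl2) should give 2-bromo-6-hydroxy-4-[(triisopropylsilyl)oxy]benzaldehyde F4.
  - Benzylation (BnBr, K2CO3, DMF) should give 2-(benzyloxy)-6-bromo-4-[(triisopropylsilyl)oxy]benzaldehyde F5.
  - Bu4NF in THF should release 2-(benzyloxy)-6-bromo-4-hydroxybenzaldehyde F6.
  - Acylation of F6 with acid chloride 6 (Et3N, DMAP) rejoins the route at 8.

**Step 1.**
- What may go wrong: formylation at C2 between the two hydroxyls, O-formylation, or low conversion of the bromine-deactivated ring.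
- Fallback: starting from 1, the order of protection and formylation is inverted.
  - Benzylation (BnBr, K2CO3, DMF) should give 1,3-bis(benzyloxy)-5-bromobenzene F7.
  - Vilsmeier–Haack formylation (POCl3, DMF, 80 °C, then aqueous NaOAc) passes through [2,4-bis(benzyloxy)-6-bromobenzylidene]dimethyliminium chloride F8 and rejoins the route at 4.
  - The portion of 4 needed for step 4 is debenzylated with BCl3 (CH2Cl2, −78 °C) to supply 3.

**Step 5.**
- What may go wrong: while the sluggish hydrogen-bonded phenol is being alkylated, carbonate or phenoxide may transfer or cleave the activated aryl ester.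
- Fallback: starting from 7, the anionic alkylation is replaced by a Mitsunobu etherification with benzyl alcohol (PPh3, diisopropyl azodicarboxylate, THF, 0 °C → rt). This works through an alkoxyphosphonium ion under neutral conditions and returns directly to 8; no new compound is made.

## Further compounds

F1 | step 9 | 2-(chloromethyl)non-1-ene | C=C(CCl)CCCCCCC
F2 | step 9 | tributyl(2-methylidenenonyl)stannane | C=C(CCCCCCC)C[Sn](CCCC)(CCCC)CCCC
F3 | step 9 | methyl 2-(benzyloxy)-4-{[2,4-bis(benzyloxy)-6-(2-methylidenenonyl)benzoyl]oxy}-6-(2-methylidenenonyl)benzoate | CCCCCCCC(=C)Cc1cc(OCc2ccccc2)cc(OCc2ccccc2)c1C(=O)Oc1cc(OCc2ccccc2)c(C(=O)OC)c(CC(=C)CCCCCCC)c1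
F4 | step 4 | 2-bromo-6-hydroxy-4-[(triisopropylsilyl)oxy]benzaldehyde | O=Cc1c(O)cc(O[Si](C(C)C)(C(C)C)C(C)C)cc1Br
F5 | step 4 | 2-(benzyloxy)-6-bromo-4-[(triisopropylsilyl)oxy]benzaldehyde | O=Cc1c(OCc2ccccc2)cc(O[Si](C(C)C)(C(C)C)C(C)C)cc1Br
F6 | step 4 | 2-(benzyloxy)-6-bromo-4-hydroxybenzaldehyde | O=Cc1c(OCc2ccccc2)cc(O)cc1Br
F7 | step 1 | 1,3-bis(benzyloxy)-5-bromobenzene | Brc1cc(OCc2ccccc2)cc(OCc2ccccc2)c1
F8 | step 1 | [2,4-bis(benzyloxy)-6-bromobenzylidene]dimethyliminium chloride | C[N+](C)=Cc1c(OCc2ccccc2)cc(OCc2ccccc2)cc1Br.[Cl-]
F0 | step 5 | none | none
A1 | alternative 1 | methyl 4-({2,4-dihydroxy-6-[(2-heptyl-1,3-dioxolan-2-yl)methyl]benzoyl}oxy)-6-[(2-heptyl-1,3-dioxolan-2-yl)methyl]-2-hydroxybenzoate | CCCCCCCC1(Cc2cc(O)cc(O)c2C(=O)Oc2cc(O)c(C(=O)OC)c(CC3(CCCCCCC)OCCO3)c2)OCCO1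
A2 | alternative 1 | methyl 6-[(2-heptyl-1,3-dioxolan-2-yl)methyl]-4-{[8-(2-heptyl-1,3-dioxolan-2-yl)-3,5,7-trioxooctanoyl]oxy}-2-hydroxybenzoate | CCCCCCCC1(CC(=O)CC(=O)CC(=O)CC(=O)Oc2cc(O)c(C(=O)OC)c(CC3(CCCCCCC)OCCO3)c2)OCCO1
A3 | alternative 2 | methyl 2-acetoxy-4-{[2,4-diacetoxy-6-(2-oxononyl)benzoyl]oxy}-6-(2-oxononyl)benzoate | CCCCCCCC(=O)Cc1cc(OC(C)=O)cc(OC(C)=O)c1C(=O)Oc1cc(OC(C)=O)c(C(=O)OC)c(CC(=O)CCCCCCC)c1
A4 | alternative 2 | methyl 2-acetoxy-6-(bromomethyl)-4-{[2,4-diacetoxy-6-(bromomethyl)benzoyl]oxy}benzoate | BrCc1cc(OC(C)=O)cc(OC(C)=O)c1C(=O)Oc1cc(OC(C)=O)c(C(=O)OC)c(CBr)c1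
A5 | alternative 2 | heptylzinc bromide | CCCCCCC[Zn]Br
A6 | alternative 2 | carbon monoxide | [C-]#[O+]
A7 | alternative 3 | methyl 4-({2,4-dihydroxy-6-[(2-heptyl-1,3-dioxolan-2-yl)methyl]benzoyl}oxy)-6-[(2-heptyl-1,3-dioxolan-2-yl)methyl]-2-(methoxymethoxy)benzoate | CCCCCCCC1(Cc2cc(O)cc(O)c2C(=O)Oc2cc(OCOC)c(C(=O)OC)c(CC3(CCCCCCC)OCCO3)c2)OCCO1
A8 | alternative 3 | methyl 6-[(2-heptyl-1,3-dioxolan-2-yl)methyl]-4-{[4-(2-heptyl-1,3-dioxolan-2-yl)but-2-ynoyl]oxy}-2-(methoxymethoxy)benzoate | CCCCCCCC1(CC#CC(=O)Oc2cc(OCOC)c(C(=O)OC)c(CC3(CCCCCCC)OCCO3)c2)OCCO1
A9 | alternative 3 | 1-methoxy-1,3-bis(trimethylsilyloxy)buta-1,3-diene | C=C(O[Si](C)(C)C)C=C(OC)O[Si](C)(C)C
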